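**Plan**

- Retrosynthesis: the two benzyl ethers and the 7-O-methyl group come off first. Ring A is then cut at C7–C8 and C4a–C5, leaving a 2-aryl-6-(methoxymethyl)-4-pyranone (rings B and C plus C8) and a methoxymalonyl C3 unit (C5, C6, C7).
- The pyranone is opened at its ring oxygen to a 1,3,5-triketone, which two Claisen disconnections reduce to 2,5-dihydroxyacetophenone.
- Enabling feature: C5, C6, C7 and C8 of ring A all carry oxygen. The C5 and C7 oxygens stand 1,3 like the carbonyls of a malonate, and the C6 and C8 methoxy groups can ride in on the malonate carbon and on the pyranone side chain.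
- Forward: ring B is bought, ring C is closed by cyclodehydration, and ring A is annulated onto it last in one operation. A 7-O-methylation and a hydrogenolysis finish the synthesis.
- Stereochemistry: the target has no stereocentre, so nothing has to be set or preserved.

Key step: step 7

Remark: the target is achiral (no stereocentre, freely rotating aryl–chromone bond), so the SMILES given defines a single compound and the enantiomer question does not arise.

**Route**

Step 1
Reactants: 1 1-(2,5-dihydroxyphenyl)ethan-1-one
Product: 2 1-[2,5-bis(benzyloxy)phenyl]ethan-1-one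
Conditions: BnBr (2.4 equiv), K2CO3 (3 equiv), DMF, 60 °C
Reagents that add atoms: benzyl bromide BrCc1ccccc1
Why: Williamson etherification; the hydrogen-bonded 2-OH is the slower phenol, and DMF with gentle heating should carry both through.

Step 2
Reactants: 2 1-[2,5-bis(benzyloxy)phenyl]ethan-1-one
Product: 3 1-[2,5-bis(benzyloxy)phenyl]butane-1,3-dione
Conditions: NaH (2.5 equiv), EtOAc (3 equiv), THF, reflux; aq. HCl
Reagents that add atoms: ethyl acetate CCOC(C)=O
Why: crossed Claisen condensation of the methyl ketone enolate with ethyl acetate, driven by formation of the stable sodium diketonate.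

Step 3
Reactants: 3 1-[2,5-bis(benzyloxy)phenyl]butane-1,3-dione; 4 N,2-dimethoxy-N-methylacetamide
Product: 5 1-[2,5-bis(benzyloxy)phenyl]-6-methoxyhexane-1,3,5-trione
Conditions: LDA (2.1 equiv), THF, −78 → 0 °C; then 4 (1.1 equiv), −78 → 0 °C; aq. NH4Cl/HCl
Reagents that add atoms: none
Why: Claisen-type acylation of the β-diketone dianion at its terminal, most basic carbon; the chelated tetrahedral adduct of the Weinreb amide holds back the acidic triketone until the quench, so the dianion is not consumed by proton transfer.

Step 4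
Reactants: 5 1-[2,5-bis(benzyloxy)phenyl]-6-methoxyhexane-1,3,5-trione
Product: 6 2-[2,5-bis(benzyloxy)phenyl]-6-(methoxymethyl)-4H-pyran-4-one
Conditions: p-TsOH·H2O (0.1 equiv), toluene, reflux, Dean–Stark
Reagents that add atoms: none
Why: acid-catalysed cyclodehydration of a 1,3,5-triketone, which can give only this 4-pyranone constitution; acid is chosen because base would divert the triketone into aldol aromatisation, and benzyl aryl ethers tolerate catalytic sulfonic acid.

Step 5
Reactants: 7 dimethyl 2-methoxypropanedioate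
Product: 8 2-methoxypropanedioic acid
Conditions: NaOH (2.2 equiv), H2O–MeOH, 0 °C → rt; HCl to pH 1, continuous Et2O extraction, no heating
Reagents that add atoms: sodium hydroxide [Na+].[OH-]
Why: ester saponification, kept cold and worked up without heat so that the malonic acid should not decarboxylate.

Step 6
Reactants: 8 2-methoxypropanedioic acid; 9 2,4,6-trichlorophenol
Product: 10 bis(2,4,6-trichlorophenyl) 2-methoxypropanedioate
Conditions: 9 (2.0 equiv), POCl3 (2.5 equiv), neat, 90 °C; ice-water
Reagents that add atoms: none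
Why: phosphoryl-chloride-mediated esterification of a malonic acid with an acidic phenol, the standard entry to bis(trichlorophenyl) "active" malonates, applied here to the methoxy-substituted acid.

Step 7
Reactants: 6 2-[2,5-bis(benzyloxy)phenyl]-6-(methoxymethyl)-4H-pyran-4-one; 10 bis(2,4,6-trichlorophenyl) 2-methoxypropanedioate
Product: 14 2-[2,5-bis(benzyloxy)phenyl]-5,7-dihydroxy-6,8-dimethoxy-4H-chromen-4-one, via aryloxycarbonyl(methoxy)ketene 11 (not isolated), via β-keto aryl ester 12 (not isolated), via acylketene 13 (not isolated)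
Conditions: 6, LiHMDS (2.1 equiv), THF, −78 °C; 10 (1.1 equiv) added slowly; −78 → 60 °C; aq. HCl
Reagents that add atoms: none
Why: Proposed new method: two equivalents of LiHMDS turn 6 into its laterally deprotonated dienolate and 10 into its enolate, so neither quenches the other; on warming the malonate enolate ejects trichlorophenoxide (E1cB) to acylketene 11, which the dienolate captures at its exocyclic carbon (future C8) to form C7–C8 and the enolate of 12. A second E1cB gives acylketene 13, whose enol is a dienylketene that closes onto pyranone C5 (the ring CH next to the side-chain-bearing C6, future C4a) to form C4a–C5, and two enolisations aromatise ring A. The closest known reactions are the lateral C-acylation of lithiated 2-alkyl-4-pyranones, the cyclocondensation of bis(2,4,6-trichlorophenyl) malonates with 1,3-dinucleophiles through acylketenes, and the dienylketene ring closure of the Danheiser benzannulation; their combination on a pyranone γ,α-dinucleophile is the untested part. Ring A closes by 6π-electrocyclisation of the dienylketene, which in polar terms is a 6-exo-trig Dieckmann-type attack of the dienolate α-carbon on the acyl carbon. No stereocentre is created, and the two CH(OMe) centres of 12 disappear on aromatisation. The step needs C- before O-acylation and C5 as the second nucleophile: O-acyl dienol esters are themselves acyl donors and should revert, the lithiated pyranone reacts at its γ-carbon so the pyranone stays intact, the only six-membered closure open to 13 runs through C5, and the hydrogen-bonded 5-hydroxychromone is the thermodynamic sink.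

Step 8
Reactants: 14 2-[2,5-bis(benzyloxy)phenyl]-5,7-dihydroxy-6,8-dimethoxy-4H-chromen-4-one
Product: 15 2-[2,5-bis(benzyloxy)phenyl]-5-hydroxy-6,7,8-trimethoxy-4H-chromen-4-one
Conditions: MeI (1.1 equiv), K2CO3 (1.2 equiv), acetone, rt → 40 °C
Reagents that add atoms: iodomethane CI
Why: Williamson O-methylation that should select the 7-OH, the more acidic and free phenol (para to C4=O), while the 5-OH is held in the hydrogen bond to the carbonyl.

Step 9
Reactants: 15 2-[2,5-bis(benzyloxy)phenyl]-5-hydroxy-6,7,8-trimethoxy-4H-chromen-4-one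
Product: 16 2-(2,5-dihydroxyphenyl)-5-hydroxy-6,7,8-trimethoxy-4H-chromen-4-one (5,2',5'-trihydroxy-6,7,8-trimethoxyflavone)
Conditions: H2 (1 atm), 10% Pd/C, EtOAc–MeOH, rt; filtration and isolation under argon
Reagents that add atoms: none
Why: catalytic hydrogenolysis of the two aryl benzyl ethers; the aryl methyl ethers and the chromone C2=C3 bond should be inert at 1 atm, and the oxidation-prone hydroquinone ring is protected by working under argon.

**Compound list**

1 | 1-(2,5-dihydroxyphenyl)ethan-1-one (2,5-dihydroxyacetophenone) | CC(=O)c1cc(O)ccc1O | starting material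
2 | 1-[2,5-bis(benzyloxy)phenyl]ethan-1-one | CC(=O)c1cc(OCc2ccccc2)ccc1OCc1ccccc1 | intermediate
3 | 1-[2,5-bis(benzyloxy)phenyl]butane-1,3-dione | CC(=O)CC(=O)c1cc(OCc2ccccc2)ccc1OCc1ccccc1 | intermediate
4 | N,2-dimethoxy-N-methylacetamide (Weinreb amide of methoxyacetic acid, catalogue reagent) | COCC(=O)N(C)OC | starting material
5 | 1-[2,5-bis(benzyloxy)phenyl]-6-methoxyhexane-1,3,5-trione (drawn as triketone, enolised in practice) | COCC(=O)CC(=O)CC(=O)c1cc(OCc2ccccc2)ccc1OCc1ccccc1 | intermediate
6 | 2-[2,5-bis(benzyloxy)phenyl]-6-(methoxymethyl)-4H-pyran-4-one | COCc1cc(=O)cc(-c2cc(OCc3ccccc3)ccc2OCc2ccccc2)o1 | intermediate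
7 | dimethyl 2-methoxypropanedioate (dimethyl methoxymalonate) | COC(C(=O)OC)C(=O)OC | starting material
8 | 2-methoxypropanedioic acid | COC(C(=O)O)C(=O)O | intermediate
9 | 2,4,6-trichlorophenol | Oc1c(Cl)cc(Cl)cc1Cl | starting material
10 | bis(2,4,6-trichlorophenyl) 2-methoxypropanedioate | COC(C(=O)Oc1c(Cl)cc(Cl)cc1Cl)C(=O)Oc1c(Cl)cc(Cl)cc1Cl | intermediate
11 | 2,4,6-trichlorophenyl 2-methoxy-3-oxoprop-2-enoate (acylketene from 10) | COC(=C=O)C(=O)Oc1c(Cl)cc(Cl)cc1Cl | intermediate (not isolated)
12 | 2,4,6-trichlorophenyl 4-{6-[2,5-bis(benzyloxy)phenyl]-4-oxo-4H-pyran-2-yl}-2,4-dimethoxy-3-oxobutanoate (mixture of diastereomers and enol forms) | COC(C(=O)Oc1c(Cl)cc(Cl)cc1Cl)C(=O)C(OC)c1cc(=O)cc(-c2cc(OCc3ccccc3)ccc2OCc2ccccc2)o1 | intermediate (not isolated)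
13 | 4-{6-[2,5-bis(benzyloxy)phenyl]-4-oxo-4H-pyran-2-yl}-2,4-dimethoxybut-1-ene-1,3-dione (acylketene) | COC(=C=O)C(=O)C(OC)c1cc(=O)cc(-c2cc(OCc3ccccc3)ccc2OCc2ccccc2)o1 | intermediate (not isolated)
14 | 2-[2,5-bis(benzyloxy)phenyl]-5,7-dihydroxy-6,8-dimethoxy-4H-chromen-4-one | COc1c(O)c(OC)c2oc(-c3cc(OCc4ccccc4)ccc3OCc3ccccc3)cc(=O)c2c1O | intermediate
15 | 2-[2,5-bis(benzyloxy)phenyl]-5-hydroxy-6,7,8-trimethoxy-4H-chromen-4-one | COc1c(OC)c(OC)c2oc(-c3cc(OCc4ccccc4)ccc3OCc3ccccc3)cc(=O)c2c1O | intermediate
16 | 2-(2,5-dihydroxyphenyl)-5-hydroxy-6,7,8-trimethoxy-4H-chromen-4-one (achiral) | COc1c(OC)c(O)c2c(=O)cc(-c3cc(O)ccc3O)oc2c1OC | target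

**Summary**

Total step count: 9. Longest linear sequence: 7 steps (1, 2, 3, 4, 7, 8, 9); steps 5 and 6 are the two-step malonate branch that joins at step 7.

**Steps most likely to fail**

Step 7 (the proposed annulation). Proton exchange between the two enolates, self-condensation of the ketene, or arrest after the first acyl transfer could each leave ring A unclosed. The fallback uses known flavone chemistry and sets out from 2. A haloform oxidation (NaOCl, NaOH, dioxane–water) should give 2,5-bis(benzyloxy)benzoic acid F1. This is esterified (EDC·HCl, DMAP, CH2Cl2) with the catalogue compound 1-(2-hydroxy-3,4,5,6-tetramethoxyphenyl)ethan-1-one F2 to give 2-acetyl-3,4,5,6-tetramethoxyphenyl 2,5-bis(benzyloxy)benzoate F3. A Baker–Venkataraman rearrangement (KOH, pyridine, 50 °C) should then give 1-[2,5-bis(benzyloxy)phenyl]-3-(2-hydroxy-3,4,5,6-tetramethoxyphenyl)propane-1,3-dione F4, and cyclodehydration (cat. H2SO4, AcOH, 90 °C) the flavone 2-[2,5-bis(benzyloxy)phenyl]-5,6,7,8-tetramethoxy-4H-chromen-4-one F5. Finally BCl3 (CH2Cl2, −78 → 0 °C) should cleave both benzyl ethers and, through chelation to the C4 carbonyl, only the 5-methyl ether. This fallback comes back to the route at the target 16.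

Step 3 (dianion acylation). The strongly basic dianion may enolise the amide instead of adding to it, or acylation may occur at the wrong site, leaving the diketone unconsumed. The fallback sets out from 2 and builds the pyranone through an ynedione instead of a triketone. 3-Methoxyprop-1-yne F6 is formylated (n-BuLi, THF, −78 °C; DMF) to 4-methoxybut-2-ynal F7. The lithium enolate of 2 (LDA, THF, −78 °C) adds to it in an aldol reaction to give racemic 1-[2,5-bis(benzyloxy)phenyl]-3-hydroxy-6-methoxyhex-4-yn-1-one F8. Dess–Martin oxidation should give 1-[2,5-bis(benzyloxy)phenyl]-6-methoxyhex-4-yne-1,3-dione F9, whose enol closes by 6-endo-dig oxa-Michael addition (cat. TfOH, CH2Cl2). This bypasses steps 2–4 and comes back to the route at 6.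

Step 6 (active ester formation). Thermal decarboxylation of the α-methoxymalonic acid, or ketene-type oligomerisation in hot phosphoryl chloride, could consume the acid before both ester bonds form. The fallback sets out from 8 and changes both the activation mode and the leaving group. Carbodiimide coupling (DCC, EtOAc, 0 °C) with pentafluorophenol F10 should give bis(pentafluorophenyl) 2-methoxypropanedioate F11 without heat or acid-chloride chemistry. F11 has a comparable leaving-group ability and takes the place of 10 in step 7, so the route is rejoined at 14.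

**Further compounds**

F1 | step 7 | 2,5-bis(benzyloxy)benzoic acid | OC(=O)c1cc(OCc2ccccc2)ccc1OCc1ccccc1
F2 | step 7 | 1-(2-hydroxy-3,4,5,6-tetramethoxyphenyl)ethan-1-one | CC(=O)c1c(O)c(OC)c(OC)c(OC)c1OC
F3 | step 7 | 2-acetyl-3,4,5,6-tetramethoxyphenyl 2,5-bis(benzyloxy)benzoate | CC(=O)c1c(OC(=O)c2cc(OCc3ccccc3)ccc2OCc2ccccc2)c(OC)c(OC)c(OC)c1OC
F4 | step 7 | 1-[2,5-bis(benzyloxy)phenyl]-3-(2-hydroxy-3,4,5,6-tetramethoxyphenyl)propane-1,3-dione | COc1c(O)c(C(=O)CC(=O)c2cc(OCc3ccccc3)ccc2OCc2ccccc2)c(OC)c(OC)c1OC
F5 | step 7 | 2-[2,5-bis(benzyloxy)phenyl]-5,6,7,8-tetramethoxy-4H-chromen-4-one | COc1c(OC)c(OC)c2oc(-c3cc(OCc4ccccc4)ccc3OCc3ccccc3)cc(=O)c2c1OC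
F6 | step 3 | 3-methoxyprop-1-yne | COCC#C
F7 | step 3 | 4-methoxybut-2-ynal | COCC#CC=O
F8 | step 3 | 1-[2,5-bis(benzyloxy)phenyl]-3-hydroxy-6-methoxyhex-4-yn-1-one (racemic) | COCC#CC(O)CC(=O)c1cc(OCc2ccccc2)ccc1OCc1ccccc1
F9 | step 3 | 1-[2,5-bis(benzyloxy)phenyl]-6-methoxyhex-4-yne-1,3-dione | COCC#CC(=O)CC(=O)c1cc(OCc2ccccc2)ccc1OCc1ccccc1
F10 | step 6 | pentafluorophenol | Oc1c(F)c(F)c(F)c(F)c1F
F11 | step 6 | bis(pentafluorophenyl) 2-methoxypropanedioate | COC(C(=O)Oc1c(F)c(F)c(F)c(F)c1F)C(=O)Oc1c(F)c(F)c(F)c(F)c1F
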